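The ring is numbered from the stereocentre C1 through the enoate alkene C3=C4 to C14. The plan rests on the E-trisubstituted alkene C7=C8: C8 bears a methyl group and the C9 chain, C7 the two-carbon unit C6–C5, which is what remains when 2,3-dihydrofuran is opened at its vinylic C–O bond. A single three-component step unites a limonene-derived C9 alkylcopper, 5-lithio-2,3-dihydrofuran and iodomethane, forming C8–C9 and C8–CH3, setting the E geometry and freeing the C5 alcohol. Its precursor is an acyclic homoallylic iodide with C1 (R), the Z alkene C11=C12, a dimethyl acetal at C3 and the silylated side chain. C4 then enters as a phosphonoacetate, and a Z-selective Horner–Wadsworth–Emmons reaction closes the 14-membered ring at C3=C4.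

Key step: step 13

Remark: C3 is carried as a dimethyl acetal, which the ozonolysis delivers directly and hydrolysis returns as the aldehyde, so C3 needs no redox or separate protection steps. The tertiary alcohol is carried as a TBS ether because it must survive that acidic acetalisation. TBS = tert-butyldimethylsilyl; "TBSO-heptenyl" = 6-(tert-butyldimethylsilyloxy)-6-methylhept-1-en-2-yl, bonded through its C2. The labels C1–C14 are also used for the atoms of open-chain intermediates.

Step 1
Reactants: 1 3-methylbutane-1,3-diol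
Product: 2 4-bromo-2-methylbutan-2-ol
Conditions: CBr4, PPh3, CH2Cl2, 0 °C
Reagents that add atoms: carbon tetrabromide BrC(Br)(Br)Br
Why: Appel bromination; the primary alcohol is activated and displaced by bromide far faster than the hindered tertiary alcohol.

Step 2
Reactants: 2 4-bromo-2-methylbutan-2-ol
Product: 3 tert-butyl[(4-bromo-2-methylbutan-2-yl)oxy]dimethylsilane
Conditions: TBSOTf, 2,6-lutidine, CH2Cl2, 0 °C → rt
Reagents that add atoms: tert-butyldimethylsilyl trifluoromethanesulfonate CC(C)(C)[Si](C)(C)OS(=O)(=O)C(F)(F)F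
Why: Silylation with a silyl triflate and a hindered base is the standard way to protect a tertiary alcohol, and the primary bromide is inert to it.

Step 3
Reactants: 4 (R)-limonene; 3 tert-butyl[(4-bromo-2-methylbutan-2-yl)oxy]dimethylsilane
Product: 6 (4R)-1-methyl-4-(TBSO-heptenyl)cyclohex-1-ene, via 10-lithiolimonene 5 (not isolated)
Conditions: 4 (excess), n-BuLi, TMEDA, rt, 16 h; then 3, THF, −78 °C → rt
Reagents that add atoms: none
Why: Allylic metalation/alkylation; n-BuLi·TMEDA deprotonates the isopropenyl methyl group to a 2-substituted allyllithium with equivalent termini, and SN2 attack on the primary bromide extends the side chain while the ring stereocentre is not deprotonated and keeps its R configuration.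

Step 4
Reactants: 6 (4R)-1-methyl-4-(TBSO-heptenyl)cyclohex-1-ene
Product: 8 (5R)-7,7-dimethoxy-5-(TBSO-heptenyl)heptan-2-one, via keto aldehyde 7 (not isolated)
Conditions: O3, CH2Cl2/MeOH, Sudan Red 7B, −78 °C; Me2S, −78 °C → rt; then TsOH·H2O (cat.), rt; NaHCO3
Reagents that add atoms: ozone [O-][O+]=O; methanol CO
Why: Chemoselective ozonolysis with in-situ acetalisation; ozone should take the more electron-rich trisubstituted ring alkene before the 1,1-disubstituted one, and acidic methanol acetalises the aldehyde much faster than the methyl ketone while the tertiary TBS ether tolerates the brief acid exposure.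

Step 5
Reactants: 8 (5R)-7,7-dimethoxy-5-(TBSO-heptenyl)heptan-2-one; 9 dimethyl carbonate
Product: 10 methyl (6R)-8,8-dimethoxy-6-(TBSO-heptenyl)-3-oxooctanoate
Conditions: NaH, 9 (excess), THF, reflux; aq. NH4Cl
Reagents that add atoms: none
Why: Crossed Claisen condensation; the methyl ketone is acylated at its methyl terminus and the reaction is driven by formation of the β-keto ester enolate.

Step 6
Reactants: 10 methyl (6R)-8,8-dimethoxy-6-(TBSO-heptenyl)-3-oxooctanoate
Product: 11 methyl (2E,6R)-8,8-dimethoxy-6-(TBSO-heptenyl)-3-(trifluoromethanesulfonyloxy)oct-2-enoate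
Conditions: Tf2O, aq. Me4NOH, hexanes, 5 °C
Reagents that add atoms: trifluoromethanesulfonic anhydride O=S(=O)(OS(=O)(=O)C(F)(F)F)C(F)(F)F
Why: O-Triflation of a β-keto ester enolate; with the non-chelating tetramethylammonium counterion the enolate reacts in its extended form, which should give the E enol triflate with the triflate trans to the ester.

Step 7
Reactants: 11 methyl (2E,6R)-8,8-dimethoxy-6-(TBSO-heptenyl)-3-(trifluoromethanesulfonyloxy)oct-2-enoate
Product: 12 methyl (2Z,6R)-8,8-dimethoxy-3-methyl-6-(TBSO-heptenyl)oct-2-enoate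
Conditions: MeMgBr, Fe(acac)3 (5 mol%), THF, −30 °C
Reagents that add atoms: methylmagnesium bromide C[Mg]Br
Why: Iron-catalysed Kumada-type coupling of an enol triflate; it is faster than Grignard addition to the ester and retains alkene geometry, so C13 ends cis to the ester carbon C10 (the Z alkene C11=C12).

Step 8
Reactants: 12 methyl (2Z,6R)-8,8-dimethoxy-3-methyl-6-(TBSO-heptenyl)oct-2-enoate
Product: 13 (2Z,6R)-8,8-dimethoxy-3-methyl-6-(TBSO-heptenyl)oct-2-en-1-ol
Conditions: i-Bu2AlH, CH2Cl2, −78 °C; aq. KNaC4H4O6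
Reagents that add atoms: none
Why: 1,2-Reduction of an enoate to the allylic alcohol by an aluminium hydride; acetal, silyl ether and alkenes are inert.

Step 9
Reactants: 13 (2Z,6R)-8,8-dimethoxy-3-methyl-6-(TBSO-heptenyl)oct-2-en-1-ol
Product: 15 (2Z,6R)-1-bromo-8,8-dimethoxy-3-methyl-6-(TBSO-heptenyl)oct-2-ene, via allylic mesylate 14 (not isolated)
Conditions: MsCl, Et3N, THF, −40 °C; then LiBr, THF, 0 °C
Reagents that add atoms: lithium bromide [Li+].[Br-]
Why: Mesylation followed by SN2 displacement with bromide at the primary allylic carbon under non-acidic conditions, which should preserve the Z geometry and the acetal.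

Step 10
Reactants: 15 (2Z,6R)-1-bromo-8,8-dimethoxy-3-methyl-6-(TBSO-heptenyl)oct-2-ene
Product: 16 [(3Z,7R)-9,9-dimethoxy-4-methyl-7-(TBSO-heptenyl)non-3-en-1-yl](isopropoxy)dimethylsilane
Conditions: i-PrOMe2SiCH2MgCl (from i-PrOMe2SiCH2Cl, Mg, THF), Li2CuCl4 (5 mol%), THF, −20 → 0 °C
Reagents that add atoms: (isopropoxydimethylsilyl)methylmagnesium chloride CC(C)O[Si](C)(C)C[Mg]Cl
Why: Copper-catalysed Grignard coupling with a primary allylic halide; attack at the primary carbon is favoured because γ attack would build a quaternary centre, and the silylmethyl group brings in C9 as a masked hydroxymethyl group.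

Step 11
Reactants: 16 [(3Z,7R)-9,9-dimethoxy-4-methyl-7-(TBSO-heptenyl)non-3-en-1-yl](isopropoxy)dimethylsilane
Product: 17 (3Z,7R)-9,9-dimethoxy-4-methyl-7-(TBSO-heptenyl)non-3-en-1-ol
Conditions: 30% H2O2, KF, KHCO3, THF/MeOH, rt
Reagents that add atoms: hydrogen peroxide OO
Why: Tamao oxidation; the alkoxysilane C–Si bond is oxidised to C–OH under buffered basic conditions that leave alkenes, acetal and the hindered silyl ether alone.

Step 12
Reactants: 17 (3Z,7R)-9,9-dimethoxy-4-methyl-7-(TBSO-heptenyl)non-3-en-1-ol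
Product: 18 (3Z,7R)-1-iodo-9,9-dimethoxy-4-methyl-7-(TBSO-heptenyl)non-3-ene
Conditions: I2, PPh3, imidazole, CH2Cl2, 0 °C → rt
Reagents that add atoms: iodine II
Why: Appel-type (Garegg–Samuelsson) iodination of a primary alcohol; imidazole buffers the medium so the acetal survives.

Step 13
Reactants: 18 (3Z,7R)-1-iodo-9,9-dimethoxy-4-methyl-7-(TBSO-heptenyl)non-3-ene; 19 2,3-dihydrofuran; 20 iodomethane
Product: 26 (3E,7Z,11R)-13,13-dimethoxy-4,8-dimethyl-11-(TBSO-heptenyl)trideca-3,7-dien-1-ol, via 5-lithio-2,3-dihydrofuran 21 (not isolated), via C9 alkyllithium 22 (not isolated), via C9 alkylcopper 23 (not isolated), via mixed lithium cuprate 24 (not isolated), via alkenylcopper lithium alkoxide 25 (not isolated)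
Conditions: 18, t-BuLi (2.1 equiv), Et2O/pentane, −78 °C; CuBr·SMe2, Et2O/Me2S, −78 → −40 °C; 21 (from 19, t-BuLi, THF, −78 → 0 °C), −78 °C → rt; then 20 (excess), −20 °C → rt; aq. NH4Cl/NH3
Reagents that add atoms: none
Why: Iodine–lithium exchange gives alkyllithium 22, transmetallation to copper and addition of 21 give the α-alkoxyalkenyl cuprate 24, and the C9 alkyl group then shifts from copper to C8 anti to the departing ring oxygen (1,2-metallate rearrangement with inversion at the sp2 carbon), so that copper in 25 lies cis to the C6 chain before iodomethane alkylates the C8–Cu bond with retention. The closest known reaction type is this same sequence, the metallate rearrangement of cuprates of 5-lithio-2,3-dihydrofuran followed by alkylation, which is used to build E-trisubstituted homoallylic alcohols from homoallylic iodides. No ring is closed and no stereocentre is created; the only new stereochemical element is the C7=C8 geometry. That geometry is E because the shift is stereospecifically invertive and the methylation retentive, while C1 and the Z alkene C11=C12 are spectators. The step needs clean halogen–metal exchange and alkyl transfer without side reactions, which the substrate secures by carrying only an acetal, a hindered silyl ether and unactivated alkenes, with no acidic or electrophilic site and no alkene placed for anionic cyclisation.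

Step 14
Reactants: 26 (3E,7Z,11R)-13,13-dimethoxy-4,8-dimethyl-11-(TBSO-heptenyl)trideca-3,7-dien-1-ol
Product: 27 (3E,7Z,11R)-1-iodo-13,13-dimethoxy-4,8-dimethyl-11-(TBSO-heptenyl)trideca-3,7-diene
Conditions: I2, PPh3, imidazole, CH2Cl2, 0 °C
Reagents that add atoms: iodine II
Why: Appel-type iodination of the primary C5 alcohol under buffered conditions that leave the acetal and alkenes untouched.

Step 15
Reactants: 27 (3E,7Z,11R)-1-iodo-13,13-dimethoxy-4,8-dimethyl-11-(TBSO-heptenyl)trideca-3,7-diene; 28 methyl bis(2,2,2-trifluoroethyl)phosphonoacetate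
Product: 29 methyl (5E,9Z,13R)-2-[bis(2,2,2-trifluoroethoxy)phosphoryl]-15,15-dimethoxy-6,10-dimethyl-13-(TBSO-heptenyl)pentadeca-5,9-dienoate (both epimers at the phosphonate carbon C4)
Conditions: 28 (2 equiv), NaH, DMSO/THF, rt → 45 °C
Reagents that add atoms: none
Why: SN2 C-alkylation of a stabilised phosphonoacetate carbanion by a primary iodide, with excess phosphonate to limit double alkylation; the new C4 centre is formed without control and disappears in step 17.

Step 16
Reactants: 29 methyl (5E,9Z,13R)-2-[bis(2,2,2-trifluoroethoxy)phosphoryl]-15,15-dimethoxy-6,10-dimethyl-13-(TBSO-heptenyl)pentadeca-5,9-dienoate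
Product: 30 methyl (5E,9Z,13R)-2-[bis(2,2,2-trifluoroethoxy)phosphoryl]-6,10-dimethyl-15-oxo-13-(TBSO-heptenyl)pentadeca-5,9-dienoate
Conditions: TsOH·H2O (cat.), acetone/H2O, rt
Reagents that add atoms: water O
Why: Acid-catalysed acetal hydrolysis; a dimethyl acetal of an unhindered aldehyde cleaves under mild conditions that the tertiary TBS ether, the phosphonate and the isolated alkenes tolerate.

Step 17
Reactants: 30 methyl (5E,9Z,13R)-2-[bis(2,2,2-trifluoroethoxy)phosphoryl]-6,10-dimethyl-15-oxo-13-(TBSO-heptenyl)pentadeca-5,9-dienoate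
Product: 31 methyl (1R,3Z,7E,11Z)-8,12-dimethyl-1-(TBSO-heptenyl)cyclotetradeca-3,7,11-triene-4-carboxylate (ring numbered from the stereocentre)
Conditions: K2CO3, 18-crown-6, toluene, slow addition to about 1 mM, rt
Reagents that add atoms: none
Why: Intramolecular Horner–Wadsworth–Emmons reaction of the Still–Gennari type; the electron-poor trifluoroethyl phosphonate eliminates quickly from the kinetic adduct, which should place C2 cis to the ester (3Z), and high dilution favours closure of the 14-membered ring over oligomerisation.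

Step 18
Reactants: 31 methyl (1R,3Z,7E,11Z)-8,12-dimethyl-1-(TBSO-heptenyl)cyclotetradeca-3,7,11-triene-4-carboxylate
Product: 32 methyl (1R,3Z,7E,11Z)-1-(6-hydroxy-6-methylhept-1-en-2-yl)-8,12-dimethylcyclotetradeca-3,7,11-triene-4-carboxylate (CNP0326472.1)
Conditions: HF·pyridine, pyridine, THF, 0 °C → rt
Reagents that add atoms: none
Why: Fluoride-driven desilylation of the tertiary TBS ether under buffered conditions that should not isomerise the enoate or protonate the alkenes.

Compound list
1 | 3-methylbutane-1,3-diol | CC(C)(O)CCO | starting material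
2 | 4-bromo-2-methylbutan-2-ol | CC(C)(O)CCBr | intermediate
3 | tert-butyl[(4-bromo-2-methylbutan-2-yl)oxy]dimethylsilane | CC(C)(CCBr)O[Si](C)(C)C(C)(C)C | intermediate
4 | (R)-limonene | CC1=CC[C@@H](CC1)C(C)=C | starting material
5 | 10-lithiolimonene, {2-[(1R)-4-methylcyclohex-3-en-1-yl]prop-2-en-1-yl}lithium (TMEDA complex, not isolated) | [Li]CC(=C)[C@H]1CC=C(C)CC1 | intermediate
6 | (4R)-1-methyl-4-(TBSO-heptenyl)cyclohex-1-ene | C=C(CCCC(C)(C)O[Si](C)(C)C(C)(C)C)[C@H]1CC=C(C)CC1 | intermediate
7 | (3R)-6-oxo-3-(TBSO-heptenyl)heptanal (keto aldehyde, not isolated) | C=C(CCCC(C)(C)O[Si](C)(C)C(C)(C)C)[C@H](CCC(C)=O)CC=O | intermediate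
8 | (5R)-7,7-dimethoxy-5-(TBSO-heptenyl)heptan-2-one | C=C(CCCC(C)(C)O[Si](C)(C)C(C)(C)C)[C@H](CCC(C)=O)CC(OC)OC | intermediate
9 | dimethyl carbonate | COC(=O)OC | starting material
10 | methyl (6R)-8,8-dimethoxy-6-(TBSO-heptenyl)-3-oxooctanoate | C=C(CCCC(C)(C)O[Si](C)(C)C(C)(C)C)[C@H](CCC(=O)CC(=O)OC)CC(OC)OC | intermediate
11 | methyl (2E,6R)-8,8-dimethoxy-6-(TBSO-heptenyl)-3-(trifluoromethanesulfonyloxy)oct-2-enoate | C=C(CCCC(C)(C)O[Si](C)(C)C(C)(C)C)[C@H](CC/C(OS(=O)(=O)C(F)(F)F)=C\C(=O)OC)CC(OC)OC | intermediate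
12 | methyl (2Z,6R)-8,8-dimethoxy-3-methyl-6-(TBSO-heptenyl)oct-2-enoate | C=C(CCCC(C)(C)O[Si](C)(C)C(C)(C)C)[C@H](CC/C(C)=C\C(=O)OC)CC(OC)OC | intermediate
13 | (2Z,6R)-8,8-dimethoxy-3-methyl-6-(TBSO-heptenyl)oct-2-en-1-ol | C=C(CCCC(C)(C)O[Si](C)(C)C(C)(C)C)[C@H](CC/C(C)=C\CO)CC(OC)OC | intermediate
14 | (2Z,6R)-8,8-dimethoxy-3-methyl-6-(TBSO-heptenyl)oct-2-en-1-yl methanesulfonate (not isolated) | C=C(CCCC(C)(C)O[Si](C)(C)C(C)(C)C)[C@H](CC/C(C)=C\COS(C)(=O)=O)CC(OC)OC | intermediate
15 | (2Z,6R)-1-bromo-8,8-dimethoxy-3-methyl-6-(TBSO-heptenyl)oct-2-ene | C=C(CCCC(C)(C)O[Si](C)(C)C(C)(C)C)[C@H](CC/C(C)=C\CBr)CC(OC)OC | intermediate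
16 | [(3Z,7R)-9,9-dimethoxy-4-methyl-7-(TBSO-heptenyl)non-3-en-1-yl](isopropoxy)dimethylsilane | C=C(CCCC(C)(C)O[Si](C)(C)C(C)(C)C)[C@H](CC/C(C)=C\CC[Si](C)(C)OC(C)C)CC(OC)OC | intermediate
17 | (3Z,7R)-9,9-dimethoxy-4-methyl-7-(TBSO-heptenyl)non-3-en-1-ol | C=C(CCCC(C)(C)O[Si](C)(C)C(C)(C)C)[C@H](CC/C(C)=C\CCO)CC(OC)OC | intermediate
18 | (3Z,7R)-1-iodo-9,9-dimethoxy-4-methyl-7-(TBSO-heptenyl)non-3-ene (C9 iodide, precursor of the key step) | C=C(CCCC(C)(C)O[Si](C)(C)C(C)(C)C)[C@H](CC/C(C)=C\CCI)CC(OC)OC | intermediate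
19 | 2,3-dihydrofuran | C1CC=CO1 | starting material
20 | iodomethane | CI | starting material
21 | 5-lithio-2,3-dihydrofuran (not isolated) | [Li]C1=CCCO1 | intermediate
22 | C9 alkyllithium, [(3Z,7R)-9,9-dimethoxy-4-methyl-7-(TBSO-heptenyl)non-3-en-1-yl]lithium (not isolated) | C=C(CCCC(C)(C)O[Si](C)(C)C(C)(C)C)[C@H](CC/C(C)=C\CC[Li])CC(OC)OC | intermediate
23 | C9 alkylcopper, the corresponding non-3-en-1-ylcopper (not isolated) | C=C(CCCC(C)(C)O[Si](C)(C)C(C)(C)C)[C@H](CC/C(C)=C\CC[Cu])CC(OC)OC | intermediate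
24 | lithium (C9 alkyl)(4,5-dihydrofuran-2-yl)cuprate (not isolated) | [Li+].C=C(CCCC(C)(C)O[Si](C)(C)C(C)(C)C)[C@H](CC/C(C)=C\CC[Cu-]C1=CCCO1)CC(OC)OC | intermediate
25 | alkenylcopper lithium alkoxide, copper on C8 cis to the C6 chain (not isolated) | C=C(CCCC(C)(C)O[Si](C)(C)C(C)(C)C)[C@H](CC/C(C)=C\CC/C([Cu])=C/CCO[Li])CC(OC)OC | intermediate
26 | (3E,7Z,11R)-13,13-dimethoxy-4,8-dimethyl-11-(TBSO-heptenyl)trideca-3,7-dien-1-ol (product of the key step) | C=C(CCCC(C)(C)O[Si](C)(C)C(C)(C)C)[C@H](CC/C(C)=C\CC/C(C)=C/CCO)CC(OC)OC | intermediate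
27 | (3E,7Z,11R)-1-iodo-13,13-dimethoxy-4,8-dimethyl-11-(TBSO-heptenyl)trideca-3,7-diene | C=C(CCCC(C)(C)O[Si](C)(C)C(C)(C)C)[C@H](CC/C(C)=C\CC/C(C)=C/CCI)CC(OC)OC | intermediate
28 | methyl bis(2,2,2-trifluoroethyl)phosphonoacetate | COC(=O)CP(=O)(OCC(F)(F)F)OCC(F)(F)F | starting material
29 | methyl (5E,9Z,13R)-2-[bis(2,2,2-trifluoroethoxy)phosphoryl]-15,15-dimethoxy-6,10-dimethyl-13-(TBSO-heptenyl)pentadeca-5,9-dienoate (C2 epimers) | C=C(CCCC(C)(C)O[Si](C)(C)C(C)(C)C)[C@H](CC/C(C)=C\CC/C(C)=C/CCC(C(=O)OC)P(=O)(OCC(F)(F)F)OCC(F)(F)F)CC(OC)OC | intermediate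
30 | methyl (5E,9Z,13R)-2-[bis(2,2,2-trifluoroethoxy)phosphoryl]-6,10-dimethyl-15-oxo-13-(TBSO-heptenyl)pentadeca-5,9-dienoate (C2 epimers) | C=C(CCCC(C)(C)O[Si](C)(C)C(C)(C)C)[C@H](CC/C(C)=C\CC/C(C)=C/CCC(C(=O)OC)P(=O)(OCC(F)(F)F)OCC(F)(F)F)CC=O | intermediate
31 | methyl (1R,3Z,7E,11Z)-8,12-dimethyl-1-(TBSO-heptenyl)cyclotetradeca-3,7,11-triene-4-carboxylate | C=C(CCCC(C)(C)O[Si](C)(C)C(C)(C)C)[C@H]1C/C=C(\C(=O)OC)CC/C=C(\C)CC/C=C(/C)CC1 | intermediate
32 | methyl (1R,3Z,7E,11Z)-1-(6-hydroxy-6-methylhept-1-en-2-yl)-8,12-dimethylcyclotetradeca-3,7,11-triene-4-carboxylate | C=C(CCCC(C)(C)O)[C@H]1C/C=C(\C(=O)OC)CC/C=C(\C)CC/C=C(/C)CC1 | target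

Total step count: 18. Longest linear sequence: 18 steps (1 → 32); the limonene branch joins at step 3 and runs 16 steps to the target.

Steps most likely to fail

Step 13. The alkylcopper may decompose before the 1,2-shift, or the alkenylcopper may be protonated instead of methylated, which would leave C8 without its methyl group. The fallback builds the same alkene by carbometalation instead of a metallate shift; it sets out from 18 and returns at 26. Iodide 18 would be displaced with LiC≡CH·H2NCH2CH2NH2 in DMSO to give the terminal alkyne (5Z,9R)-11,11-dimethoxy-6-methyl-9-(TBSO-heptenyl)undec-5-en-1-yne F1. Zirconium-catalysed syn-methylalumination (Me3Al, Cp2ZrCl2, CH2Cl2, kept cold with a trace of water as accelerator to spare the acetal) would put the methyl group on C8 and aluminium on C7. Conversion into the alanate with n-BuLi and opening of ethylene oxide would then add C6–C5–OH with retention and give 26 with the E geometry.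

Step 17. Oligomerisation may compete with ring closure, and ring strain in the cyclic transition state may erode the kinetic Z preference. The fallback sets the enoate geometry before the ring is closed and closes the ring at C4–C5 instead; it sets out from 27 and returns at 31. Acetal hydrolysis of 27 (TsOH·H2O, acetone/H2O) would give (3R,6Z,10E)-13-iodo-6,10-dimethyl-3-(TBSO-heptenyl)trideca-6,10-dienal F2. An intermolecular Horner–Wadsworth–Emmons reaction with methyl bromo[bis(2,2,2-trifluoroethoxy)phosphoryl]acetate (t-BuOK, 18-crown-6, THF, −78 °C) would give methyl (2E,5R,8Z,12E)-2-bromo-15-iodo-8,12-dimethyl-5-(TBSO-heptenyl)pentadeca-2,8,12-trienoate F3, in which C2 is already cis to the ester. Zinc insertion into the primary C–I bond (Zn, LiCl, THF) and an intramolecular Negishi coupling at the alkenyl bromide (Pd(PPh3)4, THF, high dilution) would form C4–C5 with retention and give 31.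

Step 15. The hindered, weakly nucleophilic phosphonate anion may react slowly, so that E2 elimination of the homoallylic iodide to a conjugated diene and double alkylation take over. The fallback brings in carbon first and phosphorus afterwards; it sets out from 27 and returns at 29. Alkylation of sodium dimethyl malonate (NaH, THF/DMF), a small and more nucleophilic carbanion, would give dimethyl 2-[(3E,7Z,11R)-13,13-dimethoxy-4,8-dimethyl-11-(TBSO-heptenyl)trideca-3,7-dien-1-yl]propanedioate F4. Krapcho demethoxycarbonylation (LiCl, wet DMSO, heat) would give methyl (5E,9Z,13R)-15,15-dimethoxy-6,10-dimethyl-13-(TBSO-heptenyl)pentadeca-5,9-dienoate F5. C-Phosphorylation of its enolate (LiN(i-Pr)2, 2 equiv, THF, −78 °C; then bis(2,2,2-trifluoroethyl) phosphorochloridate) would give 29.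

Further compounds
F1 | step 13 | (5Z,9R)-11,11-dimethoxy-6-methyl-9-(TBSO-heptenyl)undec-5-en-1-yne | C=C(CCCC(C)(C)O[Si](C)(C)C(C)(C)C)[C@H](CC/C(C)=C\CCC#C)CC(OC)OC
F2 | step 17 | (3R,6Z,10E)-13-iodo-6,10-dimethyl-3-(TBSO-heptenyl)trideca-6,10-dienal | C=C(CCCC(C)(C)O[Si](C)(C)C(C)(C)C)[C@H](CC/C(C)=C\CC/C(C)=C/CCI)CC=O
F3 | step 17 | methyl (2E,5R,8Z,12E)-2-bromo-15-iodo-8,12-dimethyl-5-(TBSO-heptenyl)pentadeca-2,8,12-trienoate | C=C(CCCC(C)(C)O[Si](C)(C)C(C)(C)C)[C@H](CC/C(C)=C\CC/C(C)=C/CCI)C/C=C(/Br)C(=O)OC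
F4 | step 15 | dimethyl 2-[(3E,7Z,11R)-13,13-dimethoxy-4,8-dimethyl-11-(TBSO-heptenyl)trideca-3,7-dien-1-yl]propanedioate | C=C(CCCC(C)(C)O[Si](C)(C)C(C)(C)C)[C@H](CC/C(C)=C\CC/C(C)=C/CCC(C(=O)OC)C(=O)OC)CC(OC)OC
F5 | step 15 | methyl (5E,9Z,13R)-15,15-dimethoxy-6,10-dimethyl-13-(TBSO-heptenyl)pentadeca-5,9-dienoate | C=C(CCCC(C)(C)O[Si](C)(C)C(C)(C)C)[C@H](CC/C(C)=C\CC/C(C)=C/CCCC(=O)OC)CC(OC)OC
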